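The target in these flasks appears to feed its own formation, so the rule I carry is the amount of target that doubles the rate coefficient.

| flask | substrate | partner | free catalyst | time |
|---|---|---|---|---|
| south-east | 0.0800 M | 0.0880 M | 0.00240 M |  |
| north-east | 0.0400 M | 0.0480 M | 0.00240 M |  |
| west | 0.0800 M | 0.180 M | 0.00240 M |  |
| south-west | 0.0800 M | 0.0880 M | 0.00480 M |  |
| east | 0.0260 M | 0.0290 M | 0.00240 M | 7.2 min |

| south-east run: time / min | south-east run: [target] / M | north-east run: time / min | north-east run: [target] / M | west run: time / min | west run: [target] / M | south-west run: time / min | south-west run: [target] / M |
|---|---|---|---|---|---|---|---|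
| 1.4 | 0.00701 | 1.4 | 0.00173 | 1.4 | 0.01517 | 1.4 | 0.01369 |
| 2.9 | 0.01448 | 2.9 | 0.00384 | 2.9 | 0.03205 | 2.9 | 0.02556 |
| 4.3 | 0.02153 | 4.3 | 0.00585 | 4.3 | 0.04438 | 4.3 | 0.03404 |
| 5.8 | 0.02800 | 5.8 | 0.00710 | 5.8 | 0.05554 | 5.8 | 0.04162 |
| 7.2 | 0.03340 | 7.2 | 0.00866 | 7.2 | 0.06216 | 7.2 | 0.04688 |

(scatter of a reading: 2 × 10⁻⁴ M)

* the power of [substrate] that the first rate follows, about the charge of the south-east run; measure it at two percent of substrate made into target (one fixed amount of target, the same in the runs compared)
* the power of [partner] that the first rate follows, about the charge of the south-east run; measure it at two percent of substrate made into target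
* the north-east run starts with 0.0400 M less of substrate and of partner than the south-east run, and with no target. Compared where both hold the same amount of substrate, once fifteen percent of what the north-east run was charged with has turned into target, is the north-east run faster, slower or alike (within a tenth)?
* target in the east run at 7.2 min, as a share of the substrate charged
* which of these the readings show (the product binds the second partner / the product speeds the reaction / nothing beyond the main steps / the second partner is lost in pairs / an uncatalysed path runs beside / a little impurity takes part of the catalyst at once)

- Overall: substrate + partner -> target, with free catalyst as catalyst.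
- Constant volume, constant temperature.
- "The second partner" is partner.
- An order is taken over about fifteen percent of the charge, up and down.

I divide the rate by [substrate][partner], taken at their mean amounts. In the north-east run, up to 2.9 min, with mean [target] 0.001920 M, this coefficient reads 0.755 L mol⁻¹ min⁻¹. In the south-east run, with the same catalyst charge, from 4.3 min to 7.2 min, with mean [target] 0.02746 M, it reads a higher 1.29 L mol⁻¹ min⁻¹.

A straight line through these two readings starts at 0.715 L mol⁻¹ min⁻¹ with no target. It doubles at the doubling target, 0.0343 M: the [target] at which, with 0.00240 M of free catalyst charged, the path through the target (autocatalysis) equals the path without it.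

For the east run, the fresh coefficient held for 7.2 min gives 0.003879 M. Mean [target] is then 0.001940 M, about half of that amount, which is less than the doubling target, so I treat it as a correction. It raises the rate by 5.66%, while substrate and partner fall by 7.46% and 6.69%. My reckoning is 0.003539 M, or 13.6% of the substrate charged.

The forecast gives orders 1.02 and 1.02, north-east slower, east 13.5%, close to my figure, and the verdict the product speeds the reaction: “so product must be helping”.

The simulation gives orders 1.0 and 1.0, north-east slower, east 13.6%, and the product speeds the reaction.

    2 free catalyst ⇌ catalyst dimer, settled at all times (9680 L mol⁻¹)
    catalyst dimer + substrate + partner → target + catalyst dimer (684.0 L² mol⁻² min⁻¹)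
    substrate + partner + target → 2 target (22.44 L² mol⁻² min⁻¹)

A fit in which the partner is lost by itself forecasts 18.7% for the east run. At the compared point, the north-east run holds 0.006000 M of target and the south-east run 0.04600 M, with equal substrate and partner. The doubling target therefore gives a north-east rate of 0.502 of the south-east rate, and the flask's ratio is 0.48.

The runs were generated by integration with constants of no real substance; noise was put on by code.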